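Its constants come from no measurement.

Read at 3.0 d, this flask has had time for step 1 to deliver at most 104% of the charge into a solution kept empty, so I asked how much of that ceiling the starting material really receives.

starting material 2.2 M; gas phase 150 mM (held); catalyst 1 mol%; time 3.0 d

    gas phase ⇌ dissolved gas, rate k1*(csat - [dissolved gas]) (k1 = 5.89 × 10⁻⁵ s⁻¹, csat = 150 mM)
    starting material + dissolved gas + catalyst → catalyst + target (k2 = 0.00337 L² mol⁻² s⁻¹)
    target → over-reaction product (k3 = 5.07 × 10⁻⁵ s⁻¹)

- at the start none of the gas is dissolved
- run time (flask): 3.0 d

1. amount of target at 3.0 d, in percent of the starting material charged
2. concentration of dissolved gas in solution at 3.0 d, in percent of saturation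

The half-life of dissolved gas under step 2, 1.2 h, is far shorter than 3.0 d, so I let transfer equal uptake. I named the transfer ratio: the coefficient of step 1 over the pseudo-first-order uptake constant of the full charge (k2 × catalyst × starting material), 0.361. With a the fraction of starting material left, the gas stands at tr/(tr + a) of saturation, and the gas balance over the run reads: consumed + held in solution − tr·ln a = ceiling.

Held, at 0.5 of saturation: 3.41%, leaving 101%.

Trying a = 33.3%: the left side overshoots by 5.66%.

One slope correction: a = 36.0%.

Saturation: 50.0%.

The half-life of target, 0.16 d, is also shorter than 3.0 d, so target stands near formation over k3: 3.96% of the charge.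

The weak link was that formation is sinking, at a relative rate of saturation fraction × k2 × catalyst × dissolved gas, and target trails it by the time 1/k3, so I raised the figure:

4.17%.

The forecast gave 4.1% and 51%, on the ground that “The dissolved gas quickly settles to a balance between mass transfer and catalytic uptake”.

The flask gave 4.07% of target, with 36.1% of the starting material left. In that flask the dissolved gas stood at 48.9% of saturation.

The neighbouring flask, the same one read at 40 h, takes the same transfer ratio of 0.361 and a ceiling of 57.8%. A trial at 66.7% left, with one slope correction, gave me 61.8% left, then 36.9% of saturation and, with the trailing correction, 5.15% of target. That neighbouring flask held 61.9% of the starting material, 0.0544 M of dissolved gas and 5.06% of target.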